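Start from one ratio: nucleophile charged over what the charged electrophile can take up.

    electrophile + nucleophile → acid set free + target (k1 = 0.012 M⁻¹ s⁻¹)
    nucleophile + acid set free ⇌ protonated nucleophile, settled at all times (K2 = 58 M⁻¹)
    electrophile + target ⇌ idle adduct, settled at all times (K3 = 3.3 M⁻¹)
    acid set free → by-product carried off (k4 = 0.0062 s⁻¹)
    target → over-reaction product (k5 = 0.013 s⁻¹)

electrophile 0.86 M; time 10 min

- a species is counted by the electrophile in it: one idle adduct counts as two
- amounts and yields of target count idle adduct too
- the amount of nucleophile is what is sought; it is there from the start
- in an amount of target, one idle adduct counts as one target
- what has gone from electrophile into another species counts as reacted, even if it can come back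
- run time (flask): 10 min

* the concentration of nucleophile at which the part of the electrophile that has reacted at 10 min is just 90%, in M

Take step 1 alone. One nucleophile goes per electrophile, so 0.774 M must react. At [nucleophile] equal to 0.86 M, an electrophile lasts 1.61 min on average, and the run holds 6.19 such lifetimes.

Add step 2. At that same [nucleophile], protonated nucleophile outweighs free acid set free by 49.9 to one. So each acid set free takes a second nucleophile. Define the demand as 1.72 M, which is twice the charged electrophile: one nucleophile reacted and one protonated per electrophile. The ratio is charged nucleophile over demand. The part wanted of the demand is 1.55 M.

Add step 4. Free acid set free has a half-life of 1.86 min. Bound as salt it leaks through its free share, which stretches that half-life to 94.8 min at the same [nucleophile], longer than the run. The leak quickens as [nucleophile] falls and gives some nucleophile back. But the tail of step 1 needs free nucleophile too. Set these against each other; my figure stays at 1.55 M.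

Add steps 3 and 5. Free target has a half-life of 0.889 min, and the run holds 11.3 of them. Expect little idle adduct at the end. Neither step takes nucleophile.

The forecast gives 1.6 M, with a range of 1.48 M to 1.75 M, since each electrophile “uses one nucleophile and ties up a second as its salt”. That is higher than my figure.

The flask needs 1.56 M, inside that range. At 10.0 min, 12.9% of the charged nucleophile in this flask is still free. Divide by the demand: the ratio is 0.907, close to the part wanted. Now halve the electrophile and leave the nucleophile as it is. The demand falls to 0.860 M, the ratio rises to 1.81, above one, and in that flask 99.5% of the electrophile has reacted at the end of the run.

(The numbers stand for no real mixture; the flask was simulated.)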